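Ring A (C1–C5) plus the exocyclic carbon C6 is a disguised p-menthane. With C6 reinserted between C1 and C5, the C1 methyl and the C4 isopropyl carbinol sit para on a cyclohexanone that derives from (R)-terpinen-4-ol. The key step, a photochemical Wolff ring contraction of 2-diazocyclohexanone 8, moves C1 from C6 to C5. In one operation it closes ring A through the C1–C5 bond, carries the quaternary centre C1 over with retention and extrudes C6 as the handle for ring B. Chelation-controlled γ-silyloxyallylation (C6, C7), ring-closing metathesis (C8=C9), acylation, α-face epoxidation and global desilylation complete the target.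

Key step: step 5

Atom labels (daucane numbering): C1 = methyl-bearing ring-fusion carbon; C2, C3 = CH2 of ring A; C4 = isopropyl carbinol; C5 = ring-fusion CH; C6 = CH–O-aroyl; C7 = CHOH; C8 (methyl) and C9 = epoxide carbons; C10 = CH2. Ring A = cyclopentane C1–C5; ring B = cycloheptane C1, C5–C10. β = the face of the C1 methyl. The target is (1R,4R,5S,6R,7S,8R,9S).

Assumption: commercial (R)-(−)-terpinen-4-ol is taken to be of high enantiomeric purity, because C4 is the only source of absolute configuration in the route.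

Step 1
Reactants: 1 (R)-(−)-terpinen-4-ol
Product: 3 (5S)-5-hydroxy-2-methyl-5-(propan-2-yl)cyclohex-2-en-1-one, via allylic diol 2 (not isolated)
Conditions: SeO2 (0.3 equiv), t-BuOOH, CH2Cl2, 0 °C to rt; filtration, then MnO2, CH2Cl2, rt
Reagents that add atoms: tert-butyl hydroperoxide CC(C)(C)OO (oxygen, relayed by selenium dioxide O=[Se]=O)
Why: Riley allylic oxidation (ene reaction, then [2,3]-sigmatropic shift) should place oxygen on the ring CH2 (C6) next to the methyl-bearing alkene carbon and return the double bond to its original position, so C4, whose chirality rests only on the alkene position, is not scrambled as it would be through an allyl radical, and MnO2 converges the carbinol epimers and any enone already formed to 3.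

Step 2
Reactants: 3 (5S)-5-hydroxy-2-methyl-5-(propan-2-yl)cyclohex-2-en-1-one
Product: 4 (5S)-2-methyl-5-(propan-2-yl)-5-(triethylsilyloxy)cyclohex-2-en-1-one
Conditions: TESOTf, 2,6-lutidine, CH2Cl2, −78 to 0 °C
Reagents that add atoms: triethylsilyl triflate CC[Si](CC)(CC)OS(=O)(=O)C(F)(F)F
Why: Silylation of the hindered tertiary alcohol with the silyl triflate should block retro-aldol cleavage and dehydration–aromatisation of the β-hydroxy ketone in the basic steps that follow.

Step 3
Reactants: 4 (5S)-2-methyl-5-(propan-2-yl)-5-(triethylsilyloxy)cyclohex-2-en-1-one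
Product: 6 (2R,5S)-2-methyl-5-(propan-2-yl)-2-(prop-2-en-1-yl)-5-(triethylsilyloxy)cyclohexan-1-one, via lithium enolate 5 (not isolated)
Conditions: Li (2.2 equiv), t-BuOH (1.0 equiv), NH3(l)/THF, −78 °C; allyl bromide, −78 to −33 °C; solid NH4Cl
Reagents that add atoms: allyl bromide C=CCBr; lithium [Li] (counter-ion of 5 only)
Why: Dissolving-metal reductive alkylation of the enone gives the C6/C1 enolate regiospecifically, and allyl bromide should attack C1 axially on the half-chair that keeps isopropyl pseudo-equatorial, which places allyl cis to isopropyl and methyl cis to the silyloxy group (the 1R centre of the target).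

Step 4
Reactants: 6 (2R,5S)-2-methyl-5-(propan-2-yl)-2-(prop-2-en-1-yl)-5-(triethylsilyloxy)cyclohexan-1-one
Product: 8 (2R,5R)-6-diazo-2-methyl-5-(propan-2-yl)-2-(prop-2-en-1-yl)-5-(triethylsilyloxy)cyclohexan-1-one, via trifluoroacetyl ketone 7 (not isolated)
Conditions: LiN(SiMe3)2, THF, −78 °C; CF3CO2CH2CF3; then MsN3, Et3N, H2O (1 equiv), MeCN, rt
Reagents that add atoms: methanesulfonyl azide CS(=O)(=O)N=[N+]=[N-]; 2,2,2-trifluoroethyl trifluoroacetate O=C(OCC(F)(F)F)C(F)(F)F (acyl group of 7 only)
Why: Detrifluoroacetylative Regitz diazo transfer should work because C5 is the only enolisable position (C1 is quaternary), its transient trifluoroacetylation activates it toward the sulfonyl azide, and the low temperature keeps the β-silyloxy enolate from eliminating.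

Step 5
Reactants: 8 (2R,5R)-6-diazo-2-methyl-5-(propan-2-yl)-2-(prop-2-en-1-yl)-5-(triethylsilyloxy)cyclohexan-1-one
Product: 10 methyl (2R,5R)-2-methyl-5-(propan-2-yl)-2-(prop-2-en-1-yl)-5-(triethylsilyloxy)cyclopentane-1-carboxylate (epimers at daucane C5), via ketene 9 (not isolated)
Conditions: hν (medium-pressure mercury lamp, Pyrex filter), MeOH, 0 °C
Reagents that add atoms: methanol CO
Why: Excitation of the cyclic 2-diazoketone, whose diazo and carbonyl groups are locked s-Z, expels N2 in concert with the 1,2-shift of C1 from the carbonyl carbon C6 to the diazo carbon C5 (photochemical Wolff rearrangement), and the ring-contracted ketene 9 is intercepted by the solvent methanol. The closest known reaction type is the Wolff ring contraction of 2-diazocyclohexanones to cyclopentanecarboxylates. Ring A is closed not by an exo or endo attack but by a suprafacial 1,2-sigmatropic ring contraction (six to five), with C6 extruded as the exocyclic ester carbon. C1 migrates with retention and C4 is untouched, so both centres are carried over unchanged, whereas the new centre C5 arises by protonation of the ketene-derived enol, which is expected to be unselective or to favour the crowded epimer and is therefore corrected thermodynamically in step 6. Chemoselectivity (rearrangement rather than carbene cyclopropanation of the allyl group, a 1,2-shift from C4 or O–H insertion) is secured by direct irradiation without a metal catalyst, by the s-Z geometry and by the fact that C1 is the only group on C6 that can migrate.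

Step 6
Reactants: 10 methyl (2R,5R)-2-methyl-5-(propan-2-yl)-2-(prop-2-en-1-yl)-5-(triethylsilyloxy)cyclopentane-1-carboxylate (epimers at daucane C5)
Product: 12 (1R,2R,5R)-2-methyl-5-(propan-2-yl)-2-(prop-2-en-1-yl)-5-(triethylsilyloxy)cyclopentane-1-carbaldehyde, via epimeric aldehydes 11 (not isolated)
Conditions: i-Bu2AlH (1.2 equiv), CH2Cl2, −78 °C; aq. potassium sodium tartrate; then DBU (0.2 equiv), CH2Cl2, rt
Reagents that add atoms: none
Why: Partial reduction of the hindered ester through its stable aluminium hemiacetal is followed by base-catalysed enolisation, which should equilibrate C5 to the epimer whose formyl group lies on the face of the small groups (C1 methyl, C4 oxygen) and trans to isopropyl and allyl, that is the relative configuration of the target, while reprotonation should outrun β-elimination of the silyloxy group.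

Step 7
Reactants: 13 2-methylprop-2-en-1-ol
Product: 14 tert-butyldimethyl[(2-methylprop-2-en-1-yl)oxy]silane
Conditions: TBSCl, imidazole, CH2Cl2, rt
Reagents that add atoms: tert-butyldimethylsilyl chloride CC(C)(C)[Si](C)(C)Cl
Why: Standard imidazole-promoted silylation of a primary allylic alcohol.

Step 8
Reactants: 14 tert-butyldimethyl[(2-methylprop-2-en-1-yl)oxy]silane
Product: 16 (Z)-tributyl[3-(tert-butyldimethylsilyloxy)-2-methylprop-2-en-1-yl]stannane, via oxyallyllithium 15 (not isolated)
Conditions: s-BuLi, TMEDA, THF, −78 °C; Bu3SnCl, −78 °C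
Reagents that add atoms: tributyltin chloride CCCC[Sn](Cl)(CCCC)CCCC; sec-butyllithium [Li]C(C)CC (lithium of 15 only)
Why: α-Metalation of the allyl silyl ether at the oxygen-activated allylic CH2 gives an oxygen-chelated oxyallyl anion of Z geometry that is stannylated at its γ-terminus, and keeping the anion at −78 °C suppresses silyl migration from oxygen to carbon.

Step 9
Reactants: 12 (1R,2R,5R)-2-methyl-5-(propan-2-yl)-2-(prop-2-en-1-yl)-5-(triethylsilyloxy)cyclopentane-1-carbaldehyde; 16 (Z)-tributyl[3-(tert-butyldimethylsilyloxy)-2-methylprop-2-en-1-yl]stannane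
Product: 17 (1R,2R)-2-(tert-butyldimethylsilyloxy)-3-methyl-1-[(1S,2R,5R)-2-methyl-5-(propan-2-yl)-2-(prop-2-en-1-yl)-5-(triethylsilyloxy)cyclopentyl]but-3-en-1-ol
Conditions: Me2AlCl (2.5 equiv), CH2Cl2, −78 °C; 16 (1.5 equiv), −78 to −40 °C
Reagents that add atoms: none
Why: In this Lewis-acid-promoted SE2' addition of a γ-silyloxyallylstannane under dimethylaluminium chloride chelation control, aluminium should bridge the formyl oxygen and the cis C4 silyloxy oxygen, so the stannane attacks the chelate from the side of H-5 and away from C1 (6R), and the open transition state gives the syn (threo) C6/C7 pair that becomes the trans 6α,7β-dioxygen pattern in ring B.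

Step 10
Reactants: 17 (1R,2R)-2-(tert-butyldimethylsilyloxy)-3-methyl-1-[(1S,2R,5R)-2-methyl-5-(propan-2-yl)-2-(prop-2-en-1-yl)-5-(triethylsilyloxy)cyclopentyl]but-3-en-1-ol
Product: 18 7β-(tert-butyldimethylsilyloxy)-4β-(triethylsilyloxy)dauc-8-en-6α-ol (trans-fused; 1R,4R,5S,6R,7R)
Conditions: second-generation Hoveyda–Grubbs catalyst RuCl2(SIMes)(=CH-C6H4-2-O-i-Pr) (10 mol %), toluene (2 mM), 80 °C
Reagents that add atoms: none
Why: Ring-closing metathesis of the allyl group with the isopropenyl group closes ring B as its trisubstituted Z C8=C9 alkene, a closure well known for cycloheptenes and driven by loss of ethene.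

Step 11
Reactants: 19 4-hydroxybenzoic acid
Product: 21 4-(tert-butyldimethylsilyloxy)benzoic acid, via bis-silyl derivative 20 (not isolated)
Conditions: TBSCl (2.2 equiv), imidazole, DMF, rt; then AcOH/THF/H2O, rt
Reagents that add atoms: tert-butyldimethylsilyl chloride CC(C)(C)[Si](C)(C)Cl
Why: Exhaustive silylation followed by selective hydrolysis works because the silyl ester is far more labile than the aryl silyl ether.

Step 12
Reactants: 18 7β-(tert-butyldimethylsilyloxy)-4β-(triethylsilyloxy)dauc-8-en-6α-ol; 21 4-(tert-butyldimethylsilyloxy)benzoic acid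
Product: 22 7β-(tert-butyldimethylsilyloxy)-4β-(triethylsilyloxy)dauc-8-en-6α-yl 4-(tert-butyldimethylsilyloxy)benzoate
Conditions: DCC, DMAP, toluene, 60 °C
Reagents that add atoms: none
Why: Steglich esterification of the only free hydroxyl, the 6α-alcohol, whose β-oriented silyloxy neighbours at C4 and C7 point away from it.

Step 13
Reactants: 22 7β-(tert-butyldimethylsilyloxy)-4β-(triethylsilyloxy)dauc-8-en-6α-yl 4-(tert-butyldimethylsilyloxy)benzoate
Product: 23 8α,9α-epoxy-7β-(tert-butyldimethylsilyloxy)-4β-(triethylsilyloxy)daucan-6α-yl 4-(tert-butyldimethylsilyloxy)benzoate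
Conditions: dimethyldioxirane, acetone/CH2Cl2, −40 to 0 °C
Reagents that add atoms: dimethyldioxirane CC1(C)OO1
Why: Neutral dioxirane epoxidation of the only alkene should deliver oxygen to the α face (8S,9S), because the β face is covered by the allylic C7 silyloxy group and the angular C1 methyl.

Step 14
Reactants: 23 8α,9α-epoxy-7β-(tert-butyldimethylsilyloxy)-4β-(triethylsilyloxy)daucan-6α-yl 4-(tert-butyldimethylsilyloxy)benzoate
Product: 24 8α,9α-epoxy-4β,7β-dihydroxydaucan-6α-yl 4-hydroxybenzoate (target; 1R,4R,5S,6R,7S,8R,9S)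
Conditions: HF·pyridine, pyridine, THF, 0 °C to rt
Reagents that add atoms: none
Why: Fluoride-driven cleavage of all three silyl ethers in a pyridine-buffered, non-basic medium should spare the ester and the trisubstituted epoxide and avoid Payne rearrangement and C6-to-C7 acyl migration, both of which need an alkoxide.

Compound list
1 | (R)-(−)-terpinen-4-ol, (1R)-4-methyl-1-(propan-2-yl)cyclohex-3-en-1-ol | CC(C)[C@]1(O)CC=C(C)CC1 | starting material
2 | (1S)-4-methyl-1-(propan-2-yl)cyclohex-3-ene-1,5-diol (both epimers of the new carbinol, daucane C6) | CC(C)[C@]1(O)CC=C(C)C(O)C1 | intermediate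
3 | (5S)-5-hydroxy-2-methyl-5-(propan-2-yl)cyclohex-2-en-1-one | CC(C)[C@]1(O)CC=C(C)C(=O)C1 | intermediate
4 | (5S)-2-methyl-5-(propan-2-yl)-5-(triethylsilyloxy)cyclohex-2-en-1-one | CC(C)[C@]1(O[Si](CC)(CC)CC)CC=C(C)C(=O)C1 | intermediate
5 | lithium (5S)-2-methyl-5-(propan-2-yl)-5-(triethylsilyloxy)cyclohex-1-en-1-olate | CC(C)[C@]1(O[Si](CC)(CC)CC)CCC(C)=C([O-])C1.[Li+] | intermediate
6 | (2R,5S)-2-methyl-5-(propan-2-yl)-2-(prop-2-en-1-yl)-5-(triethylsilyloxy)cyclohexan-1-one (allyl cis to isopropyl) | CC(C)[C@]1(O[Si](CC)(CC)CC)CC[C@](C)(CC=C)C(=O)C1 | intermediate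
7 | 6-(trifluoroacetyl) derivative of 6 (enolised 1,3-diketone) | CC(C)[C@]1(O[Si](CC)(CC)CC)CC[C@](C)(CC=C)C(=O)C1C(=O)C(F)(F)F | intermediate
8 | (2R,5R)-6-diazo-2-methyl-5-(propan-2-yl)-2-(prop-2-en-1-yl)-5-(triethylsilyloxy)cyclohexan-1-one | CC(C)[C@]1(O[Si](CC)(CC)CC)CC[C@](C)(CC=C)C(=O)C1=[N+]=[N-] | intermediate
9 | [(2R,5R)-2-methyl-5-(propan-2-yl)-2-(prop-2-en-1-yl)-5-(triethylsilyloxy)cyclopentylidene]methanone (ketene) | CC(C)[C@]1(O[Si](CC)(CC)CC)CC[C@](C)(CC=C)C1=C=O | intermediate
10 | methyl (2R,5R)-2-methyl-5-(propan-2-yl)-2-(prop-2-en-1-yl)-5-(triethylsilyloxy)cyclopentane-1-carboxylate (epimers at daucane C5) | CC(C)[C@]1(O[Si](CC)(CC)CC)CC[C@](C)(CC=C)C1C(=O)OC | intermediate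
11 | (2R,5R)-2-methyl-5-(propan-2-yl)-2-(prop-2-en-1-yl)-5-(triethylsilyloxy)cyclopentane-1-carbaldehyde (epimers at daucane C5) | CC(C)[C@]1(O[Si](CC)(CC)CC)CC[C@](C)(CC=C)C1C=O | intermediate
12 | (1R,2R,5R)-2-methyl-5-(propan-2-yl)-2-(prop-2-en-1-yl)-5-(triethylsilyloxy)cyclopentane-1-carbaldehyde (formyl cis to methyl and silyloxy) | CC(C)[C@]1(O[Si](CC)(CC)CC)CC[C@](C)(CC=C)[C@H]1C=O | intermediate
13 | 2-methylprop-2-en-1-ol | C=C(C)CO | starting material
14 | tert-butyldimethyl[(2-methylprop-2-en-1-yl)oxy]silane | C=C(C)CO[Si](C)(C)C(C)(C)C | intermediate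
15 | 1-(tert-butyldimethylsilyloxy)-2-methylallyllithium | C=C(C)C([Li])O[Si](C)(C)C(C)(C)C | intermediate
16 | (Z)-tributyl[3-(tert-butyldimethylsilyloxy)-2-methylprop-2-en-1-yl]stannane | CCCC[Sn](CCCC)(CCCC)C/C(C)=C\O[Si](C)(C)C(C)(C)C | intermediate
17 | (1R,2R)-2-(tert-butyldimethylsilyloxy)-3-methyl-1-[(1S,2R,5R)-2-methyl-5-(propan-2-yl)-2-(prop-2-en-1-yl)-5-(triethylsilyloxy)cyclopentyl]but-3-en-1-ol | CC(C)[C@]1(O[Si](CC)(CC)CC)CC[C@](C)(CC=C)[C@H]1[C@@H](O)[C@H](O[Si](C)(C)C(C)(C)C)C(C)=C | intermediate
18 | 7β-(tert-butyldimethylsilyloxy)-4β-(triethylsilyloxy)dauc-8-en-6α-ol (1R,4R,5S,6R,7R) | CC(C)[C@]1(O[Si](CC)(CC)CC)CC[C@]2(C)CC=C(C)[C@@H](O[Si](C)(C)C(C)(C)C)[C@H](O)[C@H]21 | intermediate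
19 | 4-hydroxybenzoic acid | OC(=O)c1ccc(O)cc1 | starting material
20 | tert-butyldimethylsilyl 4-(tert-butyldimethylsilyloxy)benzoate | CC(C)(C)[Si](C)(C)OC(=O)c1ccc(O[Si](C)(C)C(C)(C)C)cc1 | intermediate
21 | 4-(tert-butyldimethylsilyloxy)benzoic acid | OC(=O)c1ccc(O[Si](C)(C)C(C)(C)C)cc1 | intermediate
22 | 7β-(tert-butyldimethylsilyloxy)-4β-(triethylsilyloxy)dauc-8-en-6α-yl 4-(tert-butyldimethylsilyloxy)benzoate | CC(C)[C@]1(O[Si](CC)(CC)CC)CC[C@]2(C)CC=C(C)[C@@H](O[Si](C)(C)C(C)(C)C)[C@H](OC(=O)c3ccc(O[Si](C)(C)C(C)(C)C)cc3)[C@H]21 | intermediate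
23 | 8α,9α-epoxy-7β-(tert-butyldimethylsilyloxy)-4β-(triethylsilyloxy)daucan-6α-yl 4-(tert-butyldimethylsilyloxy)benzoate | CC(C)[C@]1(O[Si](CC)(CC)CC)CC[C@]2(C)C[C@@H]3O[C@]3(C)[C@@H](O[Si](C)(C)C(C)(C)C)[C@H](OC(=O)c3ccc(O[Si](C)(C)C(C)(C)C)cc3)[C@H]21 | intermediate
24 | 8α,9α-epoxy-4β,7β-dihydroxydaucan-6α-yl 4-hydroxybenzoate (1R,4R,5S,6R,7S,8R,9S) | CC(C)[C@]1(O)CC[C@]2(C)C[C@@H]3O[C@]3(C)[C@@H](O)[C@H](OC(=O)c3ccc(O)cc3)[C@H]21 | target

Total step count: 14
Longest linear sequence: 11 steps (steps 1–6, 9, 10, 12, 13, 14)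

Steps most likely to fail

**Step 9.** The hindered tertiary silyl ether may fail to chelate, so the other formyl face is attacked. The syn preference may erode because of the extra methyl group of the stannane, and addition to the doubly neopentyl aldehyde may be sluggish. The fallback sets out from 12 and returns at 17, and it fixes both centres with a chiral auxiliary instead of the substrate.
- Commercial (S)-4-benzyloxazolidin-2-one is N-acylated (n-BuLi, (tert-butyldimethylsilyloxy)acetyl chloride) to the glycolyl imide (S)-4-benzyl-3-[(tert-butyldimethylsilyloxy)acetyl]oxazolidin-2-one F1.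
- Its Z boron enolate (Bu2BOTf, Et3N, CH2Cl2, −78 °C) is added to 12 in an Evans syn aldol reaction to give the syn-aldol imide F2.
- Me(MeO)NH·HCl/AlMe3 converts this to the Weinreb amide F3, and MeMgBr gives the methyl ketone F4.
- Petasis methylenation (Cp2TiMe2, toluene, 65 °C) turns the ketone into the isopropenyl group of 17.

**Step 5 (with its correction in step 6).** Carbene-type diversion may occur during photolysis. The ketene-derived enol may also be protonated on the open face, which leaves C5 mainly in the crowded configuration, so that the later base equilibration has to compete with β-elimination of the silyloxy group. The fallback sets out from 6 and returns at 12. It forms the same C1–C5 bond stereospecifically by a quasi-Favorskii (halohydrin semipinacol) ring contraction.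
- The lithium enolate of 6 (LiN(SiMe3)2, THF, −78 °C) is brominated with N-bromosuccinimide to the equatorial 6-bromo ketone F5. Bromine sits cis to the silyloxy group, because the axial position is syn-axial to allyl.
- LiAlH4 (THF, 0 °C to reflux) adds hydride to C6, and the alkoxide pushes C1 onto C5 anti to the bromide, with inversion at C5.
- The aldehyde formed is reduced in situ to the ring-contracted primary alcohol F6.
- Dess–Martin periodinane oxidises F6 to 12 without any epimerisation step.

**Step 3.** Facial selectivity in the alkylation of the enolate may be poor, because both C4 substituents are sizeable and the two half-chairs lie close in energy. Over-reduction or polyalkylation is also possible. The fallback sets out from 4 and returns at 6, and it replaces substrate control by catalyst control.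
- Conjugate reduction of 4 with LiBH(s-Bu)3 (THF, −78 °C) and trapping with allyl chloroformate gives the allyl enol carbonate F7.
- F7 undergoes a decarboxylative asymmetric Tsuji allylation (Pd2(dba)3, (R)-t-BuPHOX, toluene, rt; the ligand enantiomer that should favour the 2R centre) to give 6.

Further compounds
F1 | step 9 | (S)-4-benzyl-3-[(tert-butyldimethylsilyloxy)acetyl]oxazolidin-2-one | CC(C)(C)[Si](C)(C)OCC(=O)N1[C@@H](Cc2ccccc2)COC1=O
F2 | step 9 | syn-aldol imide (6R,7S; daucane labels) from F1 and 12 | CC(C)[C@]1(O[Si](CC)(CC)CC)CC[C@](C)(CC=C)[C@H]1[C@@H](O)[C@H](O[Si](C)(C)C(C)(C)C)C(=O)N1[C@@H](Cc2ccccc2)COC1=O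
F3 | step 9 | Weinreb amide derived from F2 | CC(C)[C@]1(O[Si](CC)(CC)CC)CC[C@](C)(CC=C)[C@H]1[C@@H](O)[C@H](O[Si](C)(C)C(C)(C)C)C(=O)N(C)OC
F4 | step 9 | (3S,4R)-3-(tert-butyldimethylsilyloxy)-4-hydroxy-4-[(1S,2R,5R)-2-methyl-5-(propan-2-yl)-2-(prop-2-en-1-yl)-5-(triethylsilyloxy)cyclopentyl]butan-2-one | CC(C)[C@]1(O[Si](CC)(CC)CC)CC[C@](C)(CC=C)[C@H]1[C@@H](O)[C@H](O[Si](C)(C)C(C)(C)C)C(C)=O
F5 | step 5 | 6-bromo derivative of 6, bromine equatorial and cis to the silyloxy group | CC(C)[C@]1(O[Si](CC)(CC)CC)CC[C@](C)(CC=C)C(=O)[C@H]1Br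
F6 | step 5 | [(1S,2R,5R)-2-methyl-5-(propan-2-yl)-2-(prop-2-en-1-yl)-5-(triethylsilyloxy)cyclopentyl]methanol | CC(C)[C@]1(O[Si](CC)(CC)CC)CC[C@](C)(CC=C)[C@H]1CO
F7 | step 3 | allyl (5S)-2-methyl-5-(propan-2-yl)-5-(triethylsilyloxy)cyclohex-1-en-1-yl carbonate | CC(C)[C@]1(O[Si](CC)(CC)CC)CCC(C)=C(OC(=O)OCC=C)C1
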